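## The problem

Kushenol B is a (2S)-flavanone whose ring A carries a substituent on every carbon: the ketone carbon C4 on C4a, free hydroxyls on C5 and C7, a prenyl group on C6, an (R)-lavandulyl group on C8 and the ring oxygen O1 on C8a. A synthesis has to place three different carbon groups on a 1,3,5-trioxygenated benzene in a fixed order, and it has to tell the oxygen on C8a from the other two, because ring C closed through O5 would give the 6-lavandulyl-8-prenyl isomer. The two stereocentres, C2 in ring C and C2'' in the side chain, are five bonds apart with the arene between them, so neither can direct the other; each needs its own reagent control, and C2'' is an all-carbon tertiary centre with no heteroatom handle. C2'' can epimerise whenever it stands next to a carbonyl group, and C2 is a benzylic ether of a 2',4'-dioxygenated ring that opens to the chalcone under base and ionises under acid. Three electron-rich alkenes sit next to phenolic oxygens and close to chromans under protic or Lewis acid, which rules out Friedel–Crafts and Fries chemistry and most acidic deprotections. The feature that opens the problem is the chain O8a–C8a–C8–C1''–C2''–C(isopropenyl): if the last carbon is a carbonyl, these six atoms are the ring of a 3,4-dihydrocoumarin in which C2'' is the α-carbon, and an exocyclic methylene on that carbon is C3''. Conjugate addition of a 2-methylprop-1-enyl group to this α-methylene lactone makes the C3''–C4'' bond and leaves a ring-locked enolate that can be protonated at C2'' from one face, while the lactone keeps O8a apart from O5 and O7.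

## Retrosynthesis

**25 from 24.** The last operation removes four methoxymethyl groups from flavanone 24. Acetal protection of O5, O7, O2' and O4' is preferred to silyl or benzyl ethers because the same groups must direct an ortho-lithiation, survive organometallic reagents, 170 °C and aqueous base, and leave without hydrogenation. The price is one mildly acidic step on a molecule with acid-sensitive alkenes and C2, so it is placed last and run cold.

**24 from 21 and 23.** The C2–C1' bond is cut, which removes ring B as boronic acid 23 and leaves chromone 21. The neighbouring cut, O1–C2 (closure of a 2'-hydroxychalcone), is the classical one, but it gives both C2 epimers unless an organocatalyst intervenes, and C2'' is too remote to help. Conjugate arylation of a chromone puts C2 under a chiral rhodium catalyst, and 21 has no stereocentre in ring C and cannot open to a chalcone. The forward reaction must accept an ortho-alkoxy arylboron reagent and a 5,7-dialkoxychromone and must not open the product.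

**21 from 16 through 19, 18 and 17.** Ring C is taken apart carbon by carbon. C2, with the O1–C2 bond, comes from an amide acetal through enaminone 20. C3 is the methyl group of ketone 19. C4 is the formyl carbon of salicylaldehyde 17, placed on the one free ring position of phenol 16 (the C4–C4a bond). A Lewis acid acylation at C4a is excluded by the acetals and alkenes. A photochemical acyl shift from O8a would be one step shorter but would excite an arene that carries three allyl- and homoallyl-type alkenes. The magnesium phenoxide formylation instead uses the free O8a–H to deliver the carbon to C4a under basic conditions. Phenol 16 is simpler by the whole heterocycle, and the forward steps only need to tolerate acetals and alkenes.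

**16 from 13 through 15 and 14.** The isopropenyl group is cut at C=CH2 and at C–CH3, which leads back through methyl ketone 15 and N-methoxy-N-methylamide 14 to the lactone carbonyl of 13. Opening the O8a–C(=O) bond at the same time frees O8a as the only unprotected oxygen, ready to direct the formylation. The lactone carbon is at the right oxidation level to become the isopropenyl carbon in three steps. The requirement is that C2'', which is α to a carbonyl in 13, 14 and 15, keeps its configuration.

**13 from 11 and 12.** The C3''–C4'' bond is cut, so the prenyl arm of the lavandulyl group arrives as alkenylboronate 12 and C2'' is created by protonation of an enolate. The neighbouring cuts are C2''–C3'' (enolate alkylation with bromide 3 under a chiral auxiliary) and C1''–C2'' (a benzylic electrophile of a trioxygenated arene, which is not a usable reagent). The conjugate addition is preferred because it is catalytic, needs no protecting group on O8a and starts from an achiral lactone, 11, that is three steps from phenol 6. The forward reaction has to protonate one face of a rhodium enolate faster than the enolate loses a β-hydrogen or the exocyclic alkene migrates.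

**11 from 6 and 7 through 10, 9 and 8.** The lactone C–O bond, the C8–C1'' bond and the ether O–CH2 bond are cut in turn: lactonisation of acid 10, hydrolysis of ester 9, aromatic Claisen rearrangement of ether 8, and etherification of phenol 6 with bromide 7. The sigmatropic route brings the three-carbon acrylate unit to the carbon next to the oxygen that becomes O1. Because 6 has a mirror plane through that oxygen and the prenyl-bearing carbon, its two ortho positions are identical and no regiochemical question arises. Phenol 6 is simpler by C1''–C3''. The forward sequence must keep the exocyclic double bond out of the ring, since the 3-methylcoumarin is the thermodynamic sink.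

**6 from 1 and 3 through 5, 4 and 2.** The C–O bond at the future C8a is cut back to a C–H bond (iridium-catalysed borylation to 5, then oxidation). The C6–prenyl bond is cut back to the aryllithium of bis-acetal 2 and bromide 3. A start with all three oxygens in place would require three hydroxyls to be told apart after a C-prenylation. From resorcinol 1 the two acetals are equivalent, they direct the prenyl group between them, and the third oxygen is added last at the only C–H with no ortho substituent. The forward borylation must leave the trisubstituted alkene alone.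

**23 from 2 through 22.** Ring B is cut at C–B and C–Br: para-bromination of the same bis-acetal 2 and bromine–lithium exchange give the boronic acid, so both arenes come from 1.

## Roads not taken

**Alternative 1:** Ring A is built rather than substituted. The cut removes the C8a–C8, C7–C6 and C8a–C4a bonds and leads to 3-(methoxymethoxy)-2-prenylcyclobutenone A1 and the lavandulyl-bearing triisopropylsiloxyalkyne A2. On heating, A1 opens to a vinylketene, which adds to A2; the resulting vinylcyclobutenone opens and closes again (4π then 6π) to the pentasubstituted phenol A3, free only at O8a.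
- Merits: the substitution pattern follows from the mechanism, the three oxygens emerge differentiated (free, acetal, silyl ether) in one step, and C2'' is made away from the arene.
- Weak points: C2'' still needs its own asymmetric synthesis inside A2, so the stereochemical problem is moved, not solved. A1 and A2 are each several steps from commercial materials. A3 still lacks C4 and the whole heterocycle, so the end-game is no shorter.
- Comparison: Alternative 1 is better at oxygen differentiation, since a silyl ether at O7 would allow a fluoride step in place of part of the final acidolysis, and it is more convergent. The chosen plan sets against this a six-step access to lactone 11 from resorcinol 1 that rests on symmetry, and a single catalytic step that forms the C3''–C4'' bond and the stereocentre together.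

**Alternative 2:** The cut is C3–C4 of ring C. The phenoxide–dithianyl dianion of the ring A dithiane A4 opens the (S)-aryloxirane A5 at its terminal carbon to give the (R)-carbinol A6; Mitsunobu closure of O8a onto C2 with inversion and thioacetal hydrolysis would finish the flavanone.
- Merits: the C2 configuration comes with the epoxide and does not depend on a catalyst working on a hindered chromone, and no ortho-substituted arylboron reagent is needed.
- Weak points: A4 must be made from aldehyde 17 by a Lewis acid thioacetalisation that the acetals and alkenes may not survive. The dianion is generated in a molecule with three benzylic–allylic CH2 groups. The electron-rich epoxide A5 is as easily opened at its benzylic carbon and rearranges readily. A Mitsunobu displacement at a 2,4-dialkoxybenzylic carbinol can leak through the benzylic cation. The thioacetal has to be removed with thiophilic or oxidising reagents beside three electron-rich alkenes.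
- Comparison: this road does nothing for C2'' and would have to be combined with the chosen key step. It is better in the certainty of the C2 configuration. The chosen plan sets against it two catalytic steps from ketone 19 to flavanone 24 and no sulfur to remove.

**Alternative 3:** The cut is C2''–C3''. The sodium enolate of the ring A 3-arylpropanoyl (R)-4-benzyloxazolidinone A7 is alkylated by bromide 3 to the α-prenyl imide A8.
- Merits: the facial selectivity follows a well-tested chelated enolate model, the diastereomers can be separated so that purity at C2'' can be secured, and every reaction type is established.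
- Weak points: the auxiliary is stoichiometric. A7 needs a saturated three-carbon acyl chain built ortho to a separately protected O8a, about five steps from phenol 6 against three to lactone 11. The auxiliary has to be removed before the carbonyl can become the isopropenyl carbon.
- Comparison: Alternative 3 is better in predictability and precedent. The chosen plan sets against it two to three fewer steps, catalytic chirality, and a lactone that serves as acceptor, as protecting group for O8a and as the source of the isopropenyl carbon. Because its chemistry is established, this road is kept as the fallback for the key step.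

Key step: step 7

Assumption: BINAP in step 7 is defined as the antipode that gives (R)-C2''. The (S,S)-diene in step 17 is written as the antipode expected to give (S)-C2; if its sense of induction is the reverse, the mirror-image ligand is used and nothing else changes.

## Route

Step 1
Reactants: 1 resorcinol
Product: 2 1,3-bis(methoxymethoxy)benzene
Conditions: NaH, MOMCl, DMF, 0 °C to rt
Reagents that add atoms: chloromethyl methyl ether, COCCl
Why: Williamson-type O-alkylation of both phenoxides gives the bis-acetal; the methoxymethyl ethers later direct the lithiation and withstand base, heat and organometallic reagents.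

Step 2
Reactants: 2 1,3-bis(methoxymethoxy)benzene; 3 prenyl bromide (1-bromo-3-methylbut-2-ene)
Product: 4 1,3-bis(methoxymethoxy)-2-(3-methylbut-2-en-1-yl)benzene
Conditions: n-BuLi, THF, 0 °C; CuI (10 mol%), 3, –78 °C to rt
Reagents that add atoms: none
Why: Directed ortho-metalation removes the C–H between the two acetal oxygens, and the aryllithium, passed through copper, is alkylated at the primary carbon of 3.

Step 3
Reactants: 4 1,3-bis(methoxymethoxy)-2-(3-methylbut-2-en-1-yl)benzene
Product: 6 3,5-bis(methoxymethoxy)-4-(3-methylbut-2-en-1-yl)phenol, via aryl pinacol boronate 5 (not isolated)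
Conditions: [Ir(OMe)(C8H12)]2 (1.5 mol%), 4,4'-di-tert-butyl-2,2'-bipyridine (3 mol%), B2pin2, THF, 65 °C; then NaOH, H2O2, H2O, 0 °C
Reagents that add atoms: bis(pinacolato)diboron, CC1(C)OB(OC1(C)C)B1OC(C)(C)C(C)(C)O1 (boryl group of 5 only); hydrogen peroxide, OO
Why: Iridium-catalysed arene C–H borylation is sterically controlled and should go to the only C–H without an ortho substituent, para to the prenyl group; basic peroxide oxidation of the boronate then gives the phenol without touching the trisubstituted alkene.

Step 4
Reactants: 6 3,5-bis(methoxymethoxy)-4-(3-methylbut-2-en-1-yl)phenol; 7 methyl 2-(bromomethyl)prop-2-enoate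
Product: 8 methyl 2-{[3,5-bis(methoxymethoxy)-4-(3-methylbut-2-en-1-yl)phenoxy]methyl}prop-2-enoate
Conditions: K2CO3, acetone, rt
Reagents that add atoms: none
Why: Williamson ether synthesis with a highly reactive allylic bromide; direct and allylic-transposed displacement give the same ether.

Step 5
Reactants: 8 methyl 2-{[3,5-bis(methoxymethoxy)-4-(3-methylbut-2-en-1-yl)phenoxy]methyl}prop-2-enoate
Product: 9 methyl 2-{[6-hydroxy-2,4-bis(methoxymethoxy)-3-(3-methylbut-2-en-1-yl)phenyl]methyl}prop-2-enoate
Conditions: 1,2-dichlorobenzene, BHT (cat.), 170 °C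
Reagents that add atoms: none
Why: Aromatic Claisen rearrangement to either of the two equivalent ortho carbons and tautomerisation form the C8–C1'' bond; a neutral, non-basic solvent is chosen so that no amine promotes lactonisation and double-bond migration, and any lactone 11 formed is carried into step 6.

Step 6
Reactants: 9 methyl 2-{[6-hydroxy-2,4-bis(methoxymethoxy)-3-(3-methylbut-2-en-1-yl)phenyl]methyl}prop-2-enoate
Product: 11 5,7-bis(methoxymethoxy)-3-methylidene-6-(3-methylbut-2-en-1-yl)-3,4-dihydro-2H-chromen-2-one, via hydroxy acid 10 (not isolated)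
Conditions: LiOH, THF/H2O, 0 °C to rt; 1 M HCl to pH 4, extraction into CH2Cl2; EDC·HCl, CH2Cl2, 0 °C
Reagents that add atoms: water, O (carboxyl oxygen of 10)
Why: Saponification followed by carbodiimide (Steglich-type) lactonisation of the dried extract closes the six-membered aryl lactone at 0 °C without amine base, so the exocyclic alkene should not migrate to the 3-methylcoumarin.

Step 7
Reactants: 11 5,7-bis(methoxymethoxy)-3-methylidene-6-(3-methylbut-2-en-1-yl)-3,4-dihydro-2H-chromen-2-one; 12 4,4,5,5-tetramethyl-2-(2-methylprop-1-en-1-yl)-1,3,2-dioxaborolane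
Product: 13 (3R)-5,7-bis(methoxymethoxy)-3,6-bis(3-methylbut-2-en-1-yl)-3,4-dihydro-2H-chromen-2-one
Conditions: [Rh(OH)(BINAP)]2 (3 mol%, antipode giving (3R)-13), 12 (2 equiv), 1,4-dioxane/H2O (10:1), 40 °C
Reagents that add atoms: none
Why: Proposed new method: transmetalation of 12 to the hydroxo complex gives a 2-methylprop-1-enyl complex of monovalent rhodium, which adds across the exocyclic methylene of 11 to form the C3''–C4'' bond, and the resulting oxa-π-allyl rhodium enolate is protonated by water at C2'' with return of the rhodium hydroxide; the closest known reaction type is the rhodium-catalysed conjugate addition of organoboron reagents to α-substituted acrylates with enantioselective protonation, which has not been shown for an aryl α-methylene lactone with an alkenylboron partner. No ring closes. The one new stereocentre, C2'', is controlled by the BINAP ligand, which shields one face of the enolate while the proton is delivered. The step needs facial selectivity in that protonation, and the substrate secures it by holding the enolate in a single, ring-fixed geometry, so the mixture of enolate geometries that lowers selectivity with acyclic acrylates cannot arise. It also needs conjugate addition and protonation to outrun β-hydride loss from the enolate and migration of the exocyclic alkene into the ring; a preformed, diene-free and base-free catalyst in a water-rich medium at 40 °C is chosen for that purpose, and it also removes any achiral rhodium–diene species that would give racemic product. The aryl ester makes 11 a stronger acceptor than an alkyl acrylate, so the mild temperature should suffice, and the prenyl alkene and the acetals are spectators.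

Step 8
Reactants: 13 (3R)-5,7-bis(methoxymethoxy)-3,6-bis(3-methylbut-2-en-1-yl)-3,4-dihydro-2H-chromen-2-one
Product: 14 (2R)-2-{[6-hydroxy-2,4-bis(methoxymethoxy)-3-(3-methylbut-2-en-1-yl)phenyl]methyl}-N-methoxy-N,5-dimethylhex-4-enamide
Conditions: MeNH(OMe)·HCl, AlMe3, CH2Cl2, 0 °C to rt
Reagents that add atoms: N,O-dimethylhydroxylamine hydrochloride, CNOC.Cl
Why: Aluminium amide aminolysis of the activated aryl lactone (Weinreb amide formation) opens the ring, frees O8a and is not basic enough to enolise C2''.

Step 9
Reactants: 14 (2R)-2-{[6-hydroxy-2,4-bis(methoxymethoxy)-3-(3-methylbut-2-en-1-yl)phenyl]methyl}-N-methoxy-N,5-dimethylhex-4-enamide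
Product: 15 (3R)-3-{[6-hydroxy-2,4-bis(methoxymethoxy)-3-(3-methylbut-2-en-1-yl)phenyl]methyl}-6-methylhept-5-en-2-one
Conditions: MeMgBr (3.5 equiv), THF, –20 to 0 °C
Reagents that add atoms: methylmagnesium bromide, C[Mg]Br
Why: Weinreb ketone synthesis: the first equivalent deprotonates the phenol and the chelated tetrahedral adduct prevents a second addition; 15 may stand in equilibrium with its cyclic hemiketal, which does not affect the next step.

Step 10
Reactants: 15 (3R)-3-{[6-hydroxy-2,4-bis(methoxymethoxy)-3-(3-methylbut-2-en-1-yl)phenyl]methyl}-6-methylhept-5-en-2-one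
Product: 16 3,5-bis(methoxymethoxy)-4-(3-methylbut-2-en-1-yl)-2-[(2R)-5-methyl-2-(prop-1-en-2-yl)hex-4-en-1-yl]phenol
Conditions: Ph3PCH3Br, KOtBu, THF, 0 °C
Reagents that add atoms: methyltriphenylphosphonium bromide, C[P+](c1ccccc1)(c1ccccc1)c1ccccc1.[Br-]
Why: Wittig methylenation of the methyl ketone completes the lavandulyl group; a short reaction time at 0 °C with excess ylide is meant to keep enolisation at C2'' slower than olefination.

Step 11
Reactants: 16 3,5-bis(methoxymethoxy)-4-(3-methylbut-2-en-1-yl)-2-[(2R)-5-methyl-2-(prop-1-en-2-yl)hex-4-en-1-yl]phenol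
Product: 17 2-hydroxy-4,6-bis(methoxymethoxy)-5-(3-methylbut-2-en-1-yl)-3-[(2R)-5-methyl-2-(prop-1-en-2-yl)hex-4-en-1-yl]benzaldehyde
Conditions: MgCl2, Et3N, (CH2O)n, THF, 65 °C
Reagents that add atoms: paraformaldehyde (as formaldehyde), C=O
Why: Casnati–Skattebøl ortho-formylation: the magnesium phenoxide delivers formaldehyde to the only free ortho carbon (C4a) and a second formaldehyde accepts hydride; the medium is basic, so the acetals and alkenes should be untouched.

Step 12
Reactants: 17 2-hydroxy-4,6-bis(methoxymethoxy)-5-(3-methylbut-2-en-1-yl)-3-[(2R)-5-methyl-2-(prop-1-en-2-yl)hex-4-en-1-yl]benzaldehyde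
Product: 18 6-(1-hydroxyethyl)-3,5-bis(methoxymethoxy)-4-(3-methylbut-2-en-1-yl)-2-[(2R)-5-methyl-2-(prop-1-en-2-yl)hex-4-en-1-yl]phenol (both carbinol epimers)
Conditions: MeMgBr (3 equiv), THF, –78 to 0 °C; pH 7 buffer
Reagents that add atoms: methylmagnesium bromide, C[Mg]Br
Why: Grignard addition to the aldehyde; the new carbinol centre is not controlled and is removed in step 13, and the acid-labile benzylic alcohol is used crude after a neutral work-up.

Step 13
Reactants: 18 6-(1-hydroxyethyl)-3,5-bis(methoxymethoxy)-4-(3-methylbut-2-en-1-yl)-2-[(2R)-5-methyl-2-(prop-1-en-2-yl)hex-4-en-1-yl]phenol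
Product: 19 1-{2-hydroxy-4,6-bis(methoxymethoxy)-5-(3-methylbut-2-en-1-yl)-3-[(2R)-5-methyl-2-(prop-1-en-2-yl)hex-4-en-1-yl]phenyl}ethan-1-one
Conditions: MnO2, CH2Cl2, rt
Reagents that add atoms: none
Why: MnO2 oxidation of an activated benzylic alcohol under neutral conditions gives the hydrogen-bonded ortho-hydroxyacetophenone and leaves alkenes and acetals alone.

Step 14
Reactants: 19 1-{2-hydroxy-4,6-bis(methoxymethoxy)-5-(3-methylbut-2-en-1-yl)-3-[(2R)-5-methyl-2-(prop-1-en-2-yl)hex-4-en-1-yl]phenyl}ethan-1-one
Product: 21 5,7-bis(methoxymethoxy)-6-(3-methylbut-2-en-1-yl)-8-[(2R)-5-methyl-2-(prop-1-en-2-yl)hex-4-en-1-yl]-4H-chromen-4-one, via enaminone 20 (not isolated)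
Conditions: Me2NCH(OMe)2, toluene, 95 °C; then AcOH, CH2Cl2, 40 °C
Reagents that add atoms: N,N-dimethylformamide dimethyl acetal, COC(OC)N(C)C
Why: Condensation at the acetyl methyl group gives the enaminone, and acid-assisted addition–elimination of the O8a phenol closes the pyranone (enaminone chromone synthesis); acetic acid is too weak to cleave aryl methoxymethyl ethers at this temperature.

Step 15
Reactants: 2 1,3-bis(methoxymethoxy)benzene
Product: 22 1-bromo-2,4-bis(methoxymethoxy)benzene
Conditions: NBS, MeCN, 0 °C
Reagents that add atoms: N-bromosuccinimide, O=C1CCC(=O)N1Br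
Why: Electrophilic aromatic bromination goes para to one acetal oxygen and ortho to the other; the position between the two oxygens is more hindered.

Step 16
Reactants: 22 1-bromo-2,4-bis(methoxymethoxy)benzene
Product: 23 [2,4-bis(methoxymethoxy)phenyl]boronic acid
Conditions: n-BuLi, THF, –78 °C; B(OiPr)3; aq. NH4Cl
Reagents that add atoms: triisopropyl borate, CC(C)OB(OC(C)C)OC(C)C; water, O
Why: Bromine–lithium exchange is faster than ortho-lithiation at –78 °C, and trapping with the borate and hydrolysis give the boronic acid.

Step 17
Reactants: 21 5,7-bis(methoxymethoxy)-6-(3-methylbut-2-en-1-yl)-8-[(2R)-5-methyl-2-(prop-1-en-2-yl)hex-4-en-1-yl]-4H-chromen-4-one; 23 [2,4-bis(methoxymethoxy)phenyl]boronic acid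
Product: 24 (2S)-2-[2,4-bis(methoxymethoxy)phenyl]-5,7-bis(methoxymethoxy)-6-(3-methylbut-2-en-1-yl)-8-[(2R)-5-methyl-2-(prop-1-en-2-yl)hex-4-en-1-yl]-2,3-dihydro-4H-chromen-4-one
Conditions: [RhCl(C2H4)2]2 (2.5 mol%), (S,S)-2,5-diphenylbicyclo[2.2.2]octa-2,5-diene (5.5 mol%), 23 (3 equiv), K3PO4 (0.5 equiv), toluene/H2O, 40 °C
Reagents that add atoms: none
Why: Hayashi–Miyaura asymmetric 1,4-addition to a chromone: the aryl complex of monovalent rhodium adds to C2=C3 from the face left open by the chiral diene, which sets C2 as (S), and the enolate is protonated at C3; C2'' is too remote to influence the outcome, and a weak base at 40 °C is chosen so that 24 does not open to the chalcone.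

Step 18
Reactants: 24 (2S)-2-[2,4-bis(methoxymethoxy)phenyl]-5,7-bis(methoxymethoxy)-6-(3-methylbut-2-en-1-yl)-8-[(2R)-5-methyl-2-(prop-1-en-2-yl)hex-4-en-1-yl]-2,3-dihydro-4H-chromen-4-one
Product: 25 Kushenol B, (2S)-2-(2,4-dihydroxyphenyl)-5,7-dihydroxy-6-(3-methylbut-2-en-1-yl)-8-[(2R)-5-methyl-2-(prop-1-en-2-yl)hex-4-en-1-yl]-2,3-dihydro-4H-chromen-4-one
Conditions: HCl (1.25 M in MeOH), 0 °C to rt
Reagents that add atoms: none
Why: Acid-catalysed acetal exchange with methanol removes the four methoxymethyl groups as dimethoxymethane; low temperature and short exposure are meant to keep alkene protonation and ionisation of the C2–O1 bond slower than acetal cleavage.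

## Compound list

1 | resorcinol | Oc1cccc(O)c1 | starting material
2 | 1,3-bis(methoxymethoxy)benzene | COCOc1cccc(OCOC)c1 | intermediate
3 | prenyl bromide (1-bromo-3-methylbut-2-ene) | CC(C)=CCBr | starting material
4 | 1,3-bis(methoxymethoxy)-2-(3-methylbut-2-en-1-yl)benzene | COCOc1cccc(OCOC)c1CC=C(C)C | intermediate
5 | 2-[3,5-bis(methoxymethoxy)-4-(3-methylbut-2-en-1-yl)phenyl]-4,4,5,5-tetramethyl-1,3,2-dioxaborolane | COCOc1cc(B2OC(C)(C)C(C)(C)O2)cc(OCOC)c1CC=C(C)C | intermediate
6 | 3,5-bis(methoxymethoxy)-4-(3-methylbut-2-en-1-yl)phenol | COCOc1cc(O)cc(OCOC)c1CC=C(C)C | intermediate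
7 | methyl 2-(bromomethyl)prop-2-enoate | C=C(CBr)C(=O)OC | starting material
8 | methyl 2-{[3,5-bis(methoxymethoxy)-4-(3-methylbut-2-en-1-yl)phenoxy]methyl}prop-2-enoate | COCOc1cc(OCC(=C)C(=O)OC)cc(OCOC)c1CC=C(C)C | intermediate
9 | methyl 2-{[6-hydroxy-2,4-bis(methoxymethoxy)-3-(3-methylbut-2-en-1-yl)phenyl]methyl}prop-2-enoate | C=C(Cc1c(O)cc(OCOC)c(CC=C(C)C)c1OCOC)C(=O)OC | intermediate
10 | 2-{[6-hydroxy-2,4-bis(methoxymethoxy)-3-(3-methylbut-2-en-1-yl)phenyl]methyl}prop-2-enoic acid | C=C(Cc1c(O)cc(OCOC)c(CC=C(C)C)c1OCOC)C(=O)O | intermediate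
11 | 5,7-bis(methoxymethoxy)-3-methylidene-6-(3-methylbut-2-en-1-yl)-3,4-dihydro-2H-chromen-2-one | C=C1Cc2c(OCOC)c(CC=C(C)C)c(OCOC)cc2OC1=O | intermediate
12 | 4,4,5,5-tetramethyl-2-(2-methylprop-1-en-1-yl)-1,3,2-dioxaborolane | CC(C)=CB1OC(C)(C)C(C)(C)O1 | starting material
13 | (3R)-5,7-bis(methoxymethoxy)-3,6-bis(3-methylbut-2-en-1-yl)-3,4-dihydro-2H-chromen-2-one | O=C1[C@H](CC=C(C)C)Cc2c(OCOC)c(CC=C(C)C)c(OCOC)cc2O1 | intermediate
14 | (2R)-2-{[6-hydroxy-2,4-bis(methoxymethoxy)-3-(3-methylbut-2-en-1-yl)phenyl]methyl}-N-methoxy-N,5-dimethylhex-4-enamide | CON(C)C(=O)[C@H](CC=C(C)C)Cc1c(O)cc(OCOC)c(CC=C(C)C)c1OCOC | intermediate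
15 | (3R)-3-{[6-hydroxy-2,4-bis(methoxymethoxy)-3-(3-methylbut-2-en-1-yl)phenyl]methyl}-6-methylhept-5-en-2-one | CC(=O)[C@H](CC=C(C)C)Cc1c(O)cc(OCOC)c(CC=C(C)C)c1OCOC | intermediate
16 | 3,5-bis(methoxymethoxy)-4-(3-methylbut-2-en-1-yl)-2-[(2R)-5-methyl-2-(prop-1-en-2-yl)hex-4-en-1-yl]phenol | C=C(C)[C@H](CC=C(C)C)Cc1c(O)cc(OCOC)c(CC=C(C)C)c1OCOC | intermediate
17 | 2-hydroxy-4,6-bis(methoxymethoxy)-5-(3-methylbut-2-en-1-yl)-3-[(2R)-5-methyl-2-(prop-1-en-2-yl)hex-4-en-1-yl]benzaldehyde | C=C(C)[C@H](CC=C(C)C)Cc1c(O)c(C=O)c(OCOC)c(CC=C(C)C)c1OCOC | intermediate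
18 | 6-(1-hydroxyethyl)-3,5-bis(methoxymethoxy)-4-(3-methylbut-2-en-1-yl)-2-[(2R)-5-methyl-2-(prop-1-en-2-yl)hex-4-en-1-yl]phenol (both carbinol epimers) | C=C(C)[C@H](CC=C(C)C)Cc1c(O)c(C(C)O)c(OCOC)c(CC=C(C)C)c1OCOC | intermediate
19 | 1-{2-hydroxy-4,6-bis(methoxymethoxy)-5-(3-methylbut-2-en-1-yl)-3-[(2R)-5-methyl-2-(prop-1-en-2-yl)hex-4-en-1-yl]phenyl}ethan-1-one | C=C(C)[C@H](CC=C(C)C)Cc1c(O)c(C(C)=O)c(OCOC)c(CC=C(C)C)c1OCOC | intermediate
20 | (2E)-3-(dimethylamino)-1-{2-hydroxy-4,6-bis(methoxymethoxy)-5-(3-methylbut-2-en-1-yl)-3-[(2R)-5-methyl-2-(prop-1-en-2-yl)hex-4-en-1-yl]phenyl}prop-2-en-1-one | C=C(C)[C@H](CC=C(C)C)Cc1c(O)c(C(=O)/C=C/N(C)C)c(OCOC)c(CC=C(C)C)c1OCOC | intermediate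
21 | 5,7-bis(methoxymethoxy)-6-(3-methylbut-2-en-1-yl)-8-[(2R)-5-methyl-2-(prop-1-en-2-yl)hex-4-en-1-yl]-4H-chromen-4-one | C=C(C)[C@H](CC=C(C)C)Cc1c(OCOC)c(CC=C(C)C)c(OCOC)c2c1OC=CC2=O | intermediate
22 | 1-bromo-2,4-bis(methoxymethoxy)benzene | COCOc1ccc(Br)c(OCOC)c1 | intermediate
23 | [2,4-bis(methoxymethoxy)phenyl]boronic acid | COCOc1ccc(B(O)O)c(OCOC)c1 | intermediate
24 | (2S)-2-[2,4-bis(methoxymethoxy)phenyl]-5,7-bis(methoxymethoxy)-6-(3-methylbut-2-en-1-yl)-8-[(2R)-5-methyl-2-(prop-1-en-2-yl)hex-4-en-1-yl]-2,3-dihydro-4H-chromen-4-one | C=C(C)[C@H](CC=C(C)C)Cc1c(OCOC)c(CC=C(C)C)c(OCOC)c2c1O[C@H](c1ccc(OCOC)cc1OCOC)CC2=O | intermediate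
25 | Kushenol B, (2S)-2-(2,4-dihydroxyphenyl)-5,7-dihydroxy-6-(3-methylbut-2-en-1-yl)-8-[(2R)-5-methyl-2-(prop-1-en-2-yl)hex-4-en-1-yl]-2,3-dihydro-4H-chromen-4-one | C=C(C)[C@H](CC=C(C)C)Cc1c(O)c(CC=C(C)C)c(O)c2c1O[C@H](c1ccc(O)cc1O)CC2=O | target

## Step count and least certain steps

Total: 18 steps. Longest linear sequence: 16 steps (steps 1–14, 17 and 18, from resorcinol 1); steps 15 and 16 form the two-step branch to boronic acid 23.

**Step 7 (key step).**
- What may go wrong: proton delivery to the rhodium enolate may show poor facial selectivity; the enolate may lose a β-hydrogen towards the aromatic coumarin instead of being protonated; the rhodium hydride so formed may move the exocyclic alkene of unreacted 11 into the ring; and the trisubstituted alkenyl pinacol boronate may transmetalate slowly and be lost to protodeboronation.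
- Why: the reaction type has not been run on a cyclic aryl lactone, and the coumarin is a strong thermodynamic pull.
- Fallback (known chemistry, from phenol 6 back to lactone 13): Casnati–Skattebøl formylation of 6 gives the salicylaldehyde F1, which is silylated with TIPSOTf and 2,6-lutidine to the triisopropylsilyl ether F2. Wittig olefination with the stabilised ylide of (R)-4-benzyl-3-(bromoacetyl)oxazolidinone gives the (E)-enoyl imide F3. Conjugate reduction with [(Ph3P)CuH]6, which leaves the prenyl alkene alone, gives the saturated imide F4. Evans alkylation of its sodium enolate (NaN(SiMe3)2, THF, –78 °C) with bromide 3 gives the alkylated imide F5 with the (R)-configuration at C2'' under the established chelate model. Bu4NF buffered with AcOH frees the phenol, which closes onto the imide carbonyl and expels the auxiliary, so the route is rejoined at 13.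

**Step 3.**
- What may go wrong: the pinacolborane formed during borylation may hydroborate or isomerise the prenyl alkene under iridium catalysis.
- Why: alkenes are not fully inert to iridium boryl and hydride species.
- Fallback (from 2 back to 6): the oxygen is introduced before the alkene. The same borylation of 2 gives the aryl boronate F6, which is oxidised in the flask to 3,5-bis(methoxymethoxy)phenol F7. Silylation with TIPSCl and imidazole gives the silyl ether F8. Ortho-lithiation between the two acetals and copper-mediated alkylation with 3 give the prenylated silyl ether F9, and Bu4NF releases 6.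

**Step 5.**
- What may go wrong: at the temperature the rearrangement needs, the phenol may lactonise in the flask and the double bond may then migrate into the ring, or the acrylate may polymerise.
- Why: the rearrangement of an electron-poor allyl unit is slow, and the 3-methylcoumarin is the thermodynamic end point.
- Fallback (from 6 back to 9): the C8–C1'' bond is made by polar ortho C-alkylation instead of a sigmatropic shift. The bromomagnesium phenoxide of 6 (EtMgBr, toluene) is alkylated at the ortho carbon by bromide 7 with allylic transposition at room temperature, a known behaviour of metal phenoxides in non-polar media. This gives 9 directly and makes no new compound.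

**Step 10.**
- What may go wrong: the basic ylide may enolise the methyl ketone towards C2'' and erode the configuration set in step 7.
- Why: C2'' is α to the carbonyl and the ylide is a moderately strong base.
- Fallback (from 15 back to 16): a two-stage Peterson olefination replaces the ylide. The non-basic organocerium reagent from Me3SiCH2Li and CeCl3 adds to the ketone without enolisation to give the β-hydroxysilane F10, and KH in THF then effects syn-elimination to 16.

**Step 17.**
- What may go wrong: the addition may be slow, because the arylrhodium carries an ortho acetal and the 5,7-dialkoxychromone is a poor acceptor, so protodeboronation of the electron-rich boronic acid may overtake it; base-induced opening of 24 to the chalcone would erode C2.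
- Why: both partners are at the unfavourable end of the known scope.
- Fallback (from 19 and 22 back to 24): bromide 22 is lithiated and formylated with DMF to 2,4-bis(methoxymethoxy)benzaldehyde F11. Claisen–Schmidt condensation of F11 with ketone 19 (KOH, EtOH) gives the 2'-hydroxychalcone F12. Intramolecular oxa-Michael addition under a quinine- or quinidine-derived thiourea catalyst, whichever leads to (S)-C2, closes ring C to 24. Selectivity may be lower than in the arylation, but the C2 epimers are diastereomers because of C2'' and can be separated by chromatography.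

**Step 18.**
- What may go wrong: protonation of the prenyl or isopropenyl alkenes with capture by the neighbouring phenols would form chromans, and acid ionisation of the C2–O1 bond would epimerise C2.
- Why: both processes are acid-catalysed, like the acetal cleavage itself.
- Fallback (from 24 back to 25): the acetals are exchanged rather than hydrolysed. Me3SiOTf with 2,2'-bipyridyl in CH2Cl2 at 0 °C converts the aryl methoxymethyl ethers through pyridinium intermediates, without free Brønsted acid, into the tetrakis(trimethylsilyl) ether F13, and neutral methanolysis of the silyl ethers then gives 25.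

## Further compounds

F1 | step 7 | 6-hydroxy-2,4-bis(methoxymethoxy)-3-(3-methylbut-2-en-1-yl)benzaldehyde | O=Cc1c(O)cc(OCOC)c(CC=C(C)C)c1OCOC
F2 | step 7 | 2,4-bis(methoxymethoxy)-3-(3-methylbut-2-en-1-yl)-6-{[tri(propan-2-yl)silyl]oxy}benzaldehyde | O=Cc1c(O[Si](C(C)C)(C(C)C)C(C)C)cc(OCOC)c(CC=C(C)C)c1OCOC
F3 | step 7 | (4R)-4-benzyl-3-[(2E)-3-(2,4-bis(methoxymethoxy)-3-(3-methylbut-2-en-1-yl)-6-{[tri(propan-2-yl)silyl]oxy}phenyl)prop-2-enoyl]-1,3-oxazolidin-2-one | O=C1OC[C@@H](Cc2ccccc2)N1C(=O)/C=C/c1c(O[Si](C(C)C)(C(C)C)C(C)C)cc(OCOC)c(CC=C(C)C)c1OCOC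
F4 | step 7 | (4R)-4-benzyl-3-[3-(2,4-bis(methoxymethoxy)-3-(3-methylbut-2-en-1-yl)-6-{[tri(propan-2-yl)silyl]oxy}phenyl)propanoyl]-1,3-oxazolidin-2-one | O=C1OC[C@@H](Cc2ccccc2)N1C(=O)CCc1c(O[Si](C(C)C)(C(C)C)C(C)C)cc(OCOC)c(CC=C(C)C)c1OCOC
F5 | step 7 | (4R)-4-benzyl-3-{(2R)-2-[(2,4-bis(methoxymethoxy)-3-(3-methylbut-2-en-1-yl)-6-{[tri(propan-2-yl)silyl]oxy}phenyl)methyl]-5-methylhex-4-enoyl}-1,3-oxazolidin-2-one | O=C1OC[C@@H](Cc2ccccc2)N1C(=O)[C@H](CC=C(C)C)Cc1c(O[Si](C(C)C)(C(C)C)C(C)C)cc(OCOC)c(CC=C(C)C)c1OCOC
F6 | step 3 | 2-[3,5-bis(methoxymethoxy)phenyl]-4,4,5,5-tetramethyl-1,3,2-dioxaborolane | COCOc1cc(B2OC(C)(C)C(C)(C)O2)cc(OCOC)c1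
F7 | step 3 | 3,5-bis(methoxymethoxy)phenol | COCOc1cc(O)cc(OCOC)c1
F8 | step 3 | [3,5-bis(methoxymethoxy)phenoxy]tri(propan-2-yl)silane | COCOc1cc(O[Si](C(C)C)(C(C)C)C(C)C)cc(OCOC)c1
F9 | step 3 | [3,5-bis(methoxymethoxy)-4-(3-methylbut-2-en-1-yl)phenoxy]tri(propan-2-yl)silane | COCOc1cc(O[Si](C(C)C)(C(C)C)C(C)C)cc(OCOC)c1CC=C(C)C
F0 | step 5 | none | none
F10 | step 10 | (3R)-3-{[6-hydroxy-2,4-bis(methoxymethoxy)-3-(3-methylbut-2-en-1-yl)phenyl]methyl}-2,6-dimethyl-1-(trimethylsilyl)hept-5-en-2-ol (both C2 epimers) | C[Si](C)(C)CC(C)(O)[C@H](CC=C(C)C)Cc1c(O)cc(OCOC)c(CC=C(C)C)c1OCOC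
F11 | step 17 | 2,4-bis(methoxymethoxy)benzaldehyde | COCOc1ccc(C=O)c(OCOC)c1
F12 | step 17 | (2E)-3-[2,4-bis(methoxymethoxy)phenyl]-1-{2-hydroxy-4,6-bis(methoxymethoxy)-5-(3-methylbut-2-en-1-yl)-3-[(2R)-5-methyl-2-(prop-1-en-2-yl)hex-4-en-1-yl]phenyl}prop-2-en-1-one | C=C(C)[C@H](CC=C(C)C)Cc1c(O)c(C(=O)/C=C/c2ccc(OCOC)cc2OCOC)c(OCOC)c(CC=C(C)C)c1OCOC
F13 | step 18 | (2S)-2-[2,4-bis(trimethylsilyloxy)phenyl]-6-(3-methylbut-2-en-1-yl)-8-[(2R)-5-methyl-2-(prop-1-en-2-yl)hex-4-en-1-yl]-5,7-bis(trimethylsilyloxy)-2,3-dihydro-4H-chromen-4-one | C=C(C)[C@H](CC=C(C)C)Cc1c(O[Si](C)(C)C)c(CC=C(C)C)c(O[Si](C)(C)C)c2c1O[C@H](c1ccc(O[Si](C)(C)C)cc1O[Si](C)(C)C)CC2=O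
A1 | alternative 1 | 3-(methoxymethoxy)-2-(3-methylbut-2-en-1-yl)cyclobut-2-en-1-one | O=C1CC(OCOC)=C1CC=C(C)C
A2 | alternative 1 | {[(4R)-7-methyl-4-(prop-1-en-2-yl)oct-6-en-1-yn-1-yl]oxy}tri(propan-2-yl)silane | C=C(C)[C@H](CC=C(C)C)CC#CO[Si](C(C)C)(C(C)C)C(C)C
A3 | alternative 1 | 5-(methoxymethoxy)-4-(3-methylbut-2-en-1-yl)-2-[(2R)-5-methyl-2-(prop-1-en-2-yl)hex-4-en-1-yl]-3-{[tri(propan-2-yl)silyl]oxy}phenol | C=C(C)[C@H](CC=C(C)C)Cc1c(O)cc(OCOC)c(CC=C(C)C)c1O[Si](C(C)C)(C(C)C)C(C)C
A4 | alternative 2 | 6-(1,3-dithian-2-yl)-3,5-bis(methoxymethoxy)-4-(3-methylbut-2-en-1-yl)-2-[(2R)-5-methyl-2-(prop-1-en-2-yl)hex-4-en-1-yl]phenol | C=C(C)[C@H](CC=C(C)C)Cc1c(O)c(C2SCCCS2)c(OCOC)c(CC=C(C)C)c1OCOC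
A5 | alternative 2 | (2S)-2-[2,4-bis(methoxymethoxy)phenyl]oxirane | COCOc1ccc([C@H]2CO2)c(OCOC)c1
A6 | alternative 2 | (1R)-1-[2,4-bis(methoxymethoxy)phenyl]-2-(2-{2-hydroxy-4,6-bis(methoxymethoxy)-5-(3-methylbut-2-en-1-yl)-3-[(2R)-5-methyl-2-(prop-1-en-2-yl)hex-4-en-1-yl]phenyl}-1,3-dithian-2-yl)ethan-1-ol | C=C(C)[C@H](CC=C(C)C)Cc1c(O)c(C2(C[C@@H](O)c3ccc(OCOC)cc3OCOC)SCCCS2)c(OCOC)c(CC=C(C)C)c1OCOC
A7 | alternative 3 | (4R)-4-benzyl-3-[3-(6-{[tert-butyl(dimethyl)silyl]oxy}-2,4-bis(methoxymethoxy)-3-(3-methylbut-2-en-1-yl)phenyl)propanoyl]-1,3-oxazolidin-2-one | O=C1OC[C@@H](Cc2ccccc2)N1C(=O)CCc1c(O[Si](C)(C)C(C)(C)C)cc(OCOC)c(CC=C(C)C)c1OCOC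
A8 | alternative 3 | (4R)-4-benzyl-3-{(2R)-2-[(6-{[tert-butyl(dimethyl)silyl]oxy}-2,4-bis(methoxymethoxy)-3-(3-methylbut-2-en-1-yl)phenyl)methyl]-5-methylhex-4-enoyl}-1,3-oxazolidin-2-one | O=C1OC[C@@H](Cc2ccccc2)N1C(=O)[C@H](CC=C(C)C)Cc1c(O[Si](C)(C)C(C)(C)C)cc(OCOC)c(CC=C(C)C)c1OCOC
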